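**Retrosynthetic overview**

- The route rests on the single six-membered quinone ring C1–C6. Its four-carbon part C4(=O)–C5(O)=C6(H)–C1(=O) is a ring-opened 3-alkoxycyclobutenedione, and its two-carbon part C2(O)=C3(chain) is a 1-alkoxyalkyne.
- Key disconnection: the bonds C1–C2 and C3–C4 are cut together. Forward, a maleoylcobalt complex of isopropyl semisquarate takes up (E)-1-ethoxyhenicos-16-en-1-yne in a cobalt-templated [4+2]. The only ring of the target forms here, already at the quinone oxidation level.
- The ynol ether comes from lithium ethoxyacetylide and (E)-nonadec-14-enyl iodide. The iodide comes from hex-1-yne and a C13 bromo alcohol made from tridecanedioic acid; the E alkene is set by dissolving-metal reduction of the alkyne.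
- The semisquarate comes from diisopropyl squarate by hydride reduction and acid transposition. The last step hydrolyses the two vinylogous esters at C2 and C5.

Key step: step 11

Remark: the acetal carbon of the THP ethers 4, 7 and 8 and the carbinol carbon of 15 are racemic and are lost before the target; the configuration at cobalt in 17 and 18 is left undefined; the only stereo-element of the target is the E alkene.

**Route**

Step 1
Reactants: 1 tridecanedioic acid
Product: 2 tridecane-1,13-diol
Conditions: BH3·THF, THF, 0 °C to rt; then aq. K2CO3
Reagents that add atoms: none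
Why: Borane reduction of carboxylic acids should take both acid groups to primary alcohols, and no other function is present.

Step 2
Reactants: 2 tridecane-1,13-diol
Product: 3 13-bromotridecan-1-ol
Conditions: 48% aq. HBr (1.2 equiv), toluene, reflux
Reagents that add atoms: hydrogen bromide, Br
Why: Acid-mediated SN2 monobromination of a symmetrical diol in a two-phase system, where the bromo alcohol moves into toluene and is shielded from a second substitution.

Step 3
Reactants: 3 13-bromotridecan-1-ol
Product: 4 2-[(13-bromotridecyl)oxy]oxane (THP ether)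
Conditions: 3,4-dihydro-2H-pyran, PPTS (cat.), CH2Cl2, rt
Reagents that add atoms: 3,4-dihydro-2H-pyran, C1CCOC=C1
Why: Acid-catalysed acetalisation (THP protection) masks the hydroxyl proton before the acetylide alkylation.

Step 4
Reactants: 4 2-[(13-bromotridecyl)oxy]oxane; 5 hex-1-yne
Product: 7 2-(nonadec-14-yn-1-yloxy)oxane, via lithium hex-1-ynide 6 (not isolated)
Conditions: n-BuLi, THF, −78 to 0 °C; then 4, DMPU, 0 °C to rt
Reagents that add atoms: none
Why: SN2 alkylation of a lithium acetylide by an unhindered primary bromide in a dipolar cosolvent, with the THP acetal inert to the base.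

Step 5
Reactants: 7 2-(nonadec-14-yn-1-yloxy)oxane
Product: 8 2-[(E)-nonadec-14-en-1-yloxy]oxane
Conditions: Li, NH3(l)/THF, −33 °C; then NH4Cl
Reagents that add atoms: none
Why: Dissolving-metal reduction of an internal alkyne, in which the vinyl radical anion and vinyl anion take the trans arrangement before protonation, so the E alkene is set here; an isolated alkene and the acetal are not reduced.

Step 6
Reactants: 8 2-[(E)-nonadec-14-en-1-yloxy]oxane
Product: 9 (E)-nonadec-14-en-1-ol
Conditions: TsOH·H2O (cat.), MeOH, rt
Reagents that add atoms: none
Why: Acid-catalysed transacetalisation to methanol removes the THP group under conditions that leave the isolated E alkene untouched.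

Step 7
Reactants: 9 (E)-nonadec-14-en-1-ol
Product: 10 (E)-19-iodononadec-5-ene [(E)-nonadec-14-enyl iodide]
Conditions: PPh3, I2, imidazole, CH2Cl2, 0 °C to rt
Reagents that add atoms: iodine, II
Why: Appel-type iodination of a primary alcohol through the alkoxyphosphonium iodide and SN2 displacement, with no effect on the remote alkene.

Step 8
Reactants: 10 (E)-19-iodononadec-5-ene; 11 ethoxyacetylene
Product: 13 (E)-1-ethoxyhenicos-16-en-1-yne, via lithium ethoxyacetylide 12 (not isolated)
Conditions: n-BuLi, THF, −78 °C; then 10, HMPA, −78 °C to rt; chromatography on Et3N-deactivated silica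
Reagents that add atoms: none
Why: SN2 alkylation of lithium ethoxyacetylide by a primary iodide in THF/HMPA, the standard entry to 1-ethoxyalk-1-ynes, with neutral isolation because the ynol ether is acid-sensitive.

Step 9
Reactants: 14 diisopropyl squarate
Product: 16 3-isopropoxycyclobut-3-ene-1,2-dione, via 4-hydroxy-2,3-diisopropoxycyclobut-2-en-1-one 15 (not isolated)
Conditions: LiAlH(OtBu)3, THF, −20 °C; then aq. HCl work-up and conc. HCl (cat.), CH2Cl2, rt
Reagents that add atoms: water, O
Why: 1,2-Hydride reduction of one squarate carbonyl followed by acid-induced allylic transposition (ionisation of the carbinol, water capture at the distal alkoxy carbon, loss of isopropanol) is the established route to semisquarates.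

Step 10
Reactants: 16 3-isopropoxycyclobut-3-ene-1,2-dione
Product: 18 chloro(dimethylglyoxime)(pyridine)(2-isopropoxybut-2-ene-1,4-dioyl)cobalt (trivalent cobalt; five-membered ring Co–C(=O)–C(OiPr)=CH–C(=O)), via chlorobis(triphenylphosphine)cobalt maleoyl complex 17 (not isolated)
Conditions: ClCo(PPh3)3, benzene, rt, argon; then dimethylglyoxime, pyridine, rt
Reagents that add atoms: chlorotris(triphenylphosphine)cobalt, Cl[Co-3]([P+](c1ccccc1)(c1ccccc1)c1ccccc1)([P+](c1ccccc1)(c1ccccc1)c1ccccc1)[P+](c1ccccc1)(c1ccccc1)c1ccccc1; dimethylglyoxime, CC(=NO)C(C)=NO; pyridine, c1ccncc1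
Why: Oxidative addition of monovalent cobalt into the strained bond between the two carbonyl carbons gives the trivalent-cobalt diacyl metallacycle, and exchange of the phosphines for dimethylglyoxime and pyridine gives the air-stable complex that reacts with alkynes under mild conditions.

Step 11
Reactants: 18 chloro(dimethylglyoxime)(pyridine)(2-isopropoxybut-2-ene-1,4-dioyl)cobalt; 13 (E)-1-ethoxyhenicos-16-en-1-yne
Product: 19 2-ethoxy-5-isopropoxy-3-[(E)-nonadec-14-en-1-yl]cyclohexa-2,5-diene-1,4-dione
Conditions: SnCl4 (1 equiv) premixed with 18 (slight excess), CH2Cl2, −40 °C; then 13 added slowly, −40 °C to rt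
Reagents that add atoms: none
Why: SnCl4, held in a five-membered chelate by the C4 acyl oxygen and the neighbouring C5 isopropoxy oxygen of the trivalent-cobalt metallacycle, should make C4 the most electrophilic acyl carbon, so that the ynol ether attacks it through its nucleophilic β-carbon C3 to form C3–C4 and an ethoxy-stabilised cation at C2 that collapses onto cobalt (net insertion into the Co–C4 bond, seven-membered cobaltacycle), after which reductive elimination forms C1–C2 and expels monovalent cobalt. The closest known reaction is the Lewis-acid-promoted benzoquinone synthesis from maleoylcobalt dimethylglyoxime complexes and alkynes, applied here to a new pair of partners. The single six-membered quinone ring closes as a cobalt-templated formal [4+2] (insertion, then reductive elimination) directly at the quinone oxidation level, and no stereocentre is created. The step needs the 2,5- and not the 2,6-dialkoxy pattern, that is C3 must bond to C4 and not to C1; the substrate favours this because C1 is a vinylogous ester carbonyl deactivated by the C5 oxygen, whereas C4 is ketone-like and chelation-activated, but this pairing is untested and the pattern of 19 is to be proved by HMBC before step 12. The isolated E alkene is a far weaker ligand and nucleophile than the ynol ether and should stay out of the reaction, and premixing SnCl4 with 18 keeps free Lewis acid away from the acid-sensitive alkyne.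

Step 12
Reactants: 19 2-ethoxy-5-isopropoxy-3-[(E)-nonadec-14-en-1-yl]cyclohexa-2,5-diene-1,4-dione
Product: 20 2,5-dihydroxy-3-[(E)-nonadec-14-en-1-yl]cyclohexa-2,5-diene-1,4-dione (target)
Conditions: aq. NaOH, EtOH/THF, rt to 50 °C; then aq. HCl
Reagents that add atoms: sodium hydroxide, [Na+].[OH-]
Why: Hydroxide replaces both alkoxy groups by conjugate addition–elimination at C2 and C5 (hydrolysis of vinylogous esters), the stable dianion is protonated on acidification, and the E alkene is inert to base.

**Compound list**

1 | tridecanedioic acid | OC(=O)CCCCCCCCCCCC(=O)O | starting material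
2 | tridecane-1,13-diol | OCCCCCCCCCCCCCO | intermediate
3 | 13-bromotridecan-1-ol | OCCCCCCCCCCCCCBr | intermediate
4 | 2-[(13-bromotridecyl)oxy]oxane (racemic) | BrCCCCCCCCCCCCCOC1CCCCO1 | intermediate
5 | hex-1-yne | CCCCC#C | starting material
6 | lithium hex-1-ynide | [Li]C#CCCCC | intermediate
7 | 2-(nonadec-14-yn-1-yloxy)oxane (racemic) | CCCCC#CCCCCCCCCCCCCCOC1CCCCO1 | intermediate
8 | 2-[(E)-nonadec-14-en-1-yloxy]oxane (racemic) | CCCC/C=C/CCCCCCCCCCCCCOC1CCCCO1 | intermediate
9 | (E)-nonadec-14-en-1-ol | CCCC/C=C/CCCCCCCCCCCCCO | intermediate
10 | (E)-19-iodononadec-5-ene | CCCC/C=C/CCCCCCCCCCCCCI | intermediate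
11 | ethoxyacetylene | C#COCC | starting material
12 | lithium ethoxyacetylide | [Li]C#COCC | intermediate
13 | (E)-1-ethoxyhenicos-16-en-1-yne | CCCC/C=C/CCCCCCCCCCCCCC#COCC | intermediate
14 | diisopropyl squarate | CC(C)OC1=C(OC(C)C)C(=O)C1=O | starting material
15 | 4-hydroxy-2,3-diisopropoxycyclobut-2-en-1-one (racemic) | CC(C)OC1=C(OC(C)C)C(O)C1=O | intermediate
16 | 3-isopropoxycyclobut-3-ene-1,2-dione | CC(C)OC1=CC(=O)C1=O | intermediate
17 | chlorobis(triphenylphosphine)(2-isopropoxybut-2-ene-1,4-dioyl)cobalt, trivalent cobalt | CC(C)OC1=CC(=O)[Co-2](Cl)([P+](c2ccccc2)(c2ccccc2)c2ccccc2)([P+](c2ccccc2)(c2ccccc2)c2ccccc2)C1=O | intermediate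
18 | chloro(dimethylglyoxime)(pyridine)(2-isopropoxybut-2-ene-1,4-dioyl)cobalt, trivalent cobalt | CC(C)OC1=CC(=O)[Co-3]2(Cl)([n+]3ccccc3)([N+](O)=C(C)C(C)=[N+]2O)C1=O | intermediate
19 | 2-ethoxy-5-isopropoxy-3-[(E)-nonadec-14-en-1-yl]cyclohexa-2,5-diene-1,4-dione | CCCC/C=C/CCCCCCCCCCCCCC1=C(OCC)C(=O)C=C(OC(C)C)C1=O | intermediate
20 | 2,5-dihydroxy-3-[(E)-nonadec-14-en-1-yl]cyclohexa-2,5-diene-1,4-dione | CCCC/C=C/CCCCCCCCCCCCCC1=C(O)C(=O)C=C(O)C1=O | target

**Step count**

Total: 12 steps. Longest linear sequence: 10 steps (steps 1 to 8, then 11 and 12); the squarate branch is steps 9 and 10.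

**Steps most likely to fail**

1. Step 11. The regiochemical sense could reverse if SnCl4 binds through one oxygen to the more basic vinylogous-ester oxygen on C1 instead of chelating at C4, which would steer C3 to C1. The ynol ether could also be hydrated or oligomerised by acid before it reaches cobalt. Fallback, setting out from iodide 10: purchased 1,2,4,5-tetramethoxybenzene is lithiated with n-BuLi in THF/HMPA to (2,3,5,6-tetramethoxyphenyl)lithium F1, which is alkylated by 10 to 1,2,4,5-tetramethoxy-3-[(E)-nonadec-14-en-1-yl]benzene F2. Oxidative demethylation with (NH4)2Ce(NO3)6 in MeCN/H2O at 0 °C should give 2,5-dimethoxy-3-[(E)-nonadec-14-en-1-yl]cyclohexa-2,5-diene-1,4-dione F3, in which the 2,5-pattern is fixed by the arene. Aqueous NaOH and then acid, as in step 12, return the route at target 20.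

2. Step 10. Triphenylphosphine set free during oxidative addition could add in conjugate fashion to the unhindered hydrogen-bearing ring carbon of the semisquarate, or the hydrogen-bearing maleoyl complex could decompose during ligand exchange in pyridine. Fallback, setting out from alcohol 9: oxidation with PhI(OAc)2 and catalytic TEMPO in CH2Cl2 gives (E)-nonadec-14-enal F4. A three-component reductive alkylation of purchased 2,5-dihydroxy-1,4-benzoquinone with F4 and diethyl 2,6-dimethyl-1,4-dihydropyridine-3,5-dicarboxylate (Hantzsch ester), under L-proline catalysis in CH2Cl2 at rt (Knoevenagel condensation, then hydride transfer), comes back to the route at target 20.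

3. Step 8. Substitution of the long-chain iodide by the weakly nucleophilic alkoxyacetylide could be slow in the temperature window that the reagent tolerates, and the ynol ether could be lost by hydration during isolation. Fallback, setting out from alcohol 9: Tf2O and pyridine in CH2Cl2 at −20 °C give (E)-nonadec-14-en-1-yl trifluoromethanesulfonate F5. This far more reactive electrophile alkylates lithium ethoxyacetylide 12 in THF at −78 to 0 °C without HMPA, bypasses iodide 10 and comes back to the route at ynol ether 13.

**Further compounds**

F1 | step 11 | (2,3,5,6-tetramethoxyphenyl)lithium | [Li]c1c(OC)c(OC)cc(OC)c1OC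
F2 | step 11 | 1,2,4,5-tetramethoxy-3-[(E)-nonadec-14-en-1-yl]benzene | CCCC/C=C/CCCCCCCCCCCCCc1c(OC)c(OC)cc(OC)c1OC
F3 | step 11 | 2,5-dimethoxy-3-[(E)-nonadec-14-en-1-yl]cyclohexa-2,5-diene-1,4-dione | CCCC/C=C/CCCCCCCCCCCCCC1=C(OC)C(=O)C=C(OC)C1=O
F4 | step 10 | (E)-nonadec-14-enal | CCCC/C=C/CCCCCCCCCCCCC=O
F5 | step 8 | (E)-nonadec-14-en-1-yl trifluoromethanesulfonate | CCCC/C=C/CCCCCCCCCCCCCOS(=O)(=O)C(F)(F)F
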